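Ring numbering: O1, C2 (aryl), C3 (CH2OH), C4 (aroyl), C5. The route rests on the γ-hydroxy ketone HO–CH2–C3–C4–C(=O)Ar. It is the hydrate of a 5-aryl-2,3-dihydrofuran ring (O, CH2, C3, C4, C–Ar) fused to the oxolane along C3–C4, and that enol ether is a ring-expanded isomer of an aryl ketone on a cyclopropane made of C3, C4 and the future CH2OH carbon.
Disconnections, backwards: O-debenzylation, then hydrolysis of the fused enol ether, then MgI2-catalysed Cloke–Wilson rearrangement of the 1-aroyl-4-aryl-3-oxabicyclo[3.1.0]hexane. In the hydrolysis the proton must enter C4 on the convex face of the cis-bicyclo[3.3.0] frame, which fixes the epimerisable 3,4-cis relation without base.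
The cyclopropyl ketone comes from oxidation of its carbinol, and the carbinol from Simmons–Smith methylenation of C3=C4 anti to the C2 aryl. The methylene goes in at the alcohol level because the C2–H of the corresponding enone is benzylic, α to oxygen and vinylogously acidic, so a basic ylide would endanger C2.
The 2,5-dihydrofuran comes from ring-closing metathesis of the adduct of a 2-lithioallyl ether with O-benzylsyringaldehyde. The ether derives from (S)-1-arylallyl alcohol (vinyl Grignard addition, lipase resolution), so syringaldehyde supplies both aryl rings and C2 is the only resolved centre.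
Order of ring formation: oxolane (as 2,5-dihydrofuran), cyclopropane, fused dihydrofuran (key step); water then opens the last ring.

Key step: step 9

Remark: Ar stands for 4-(benzyloxy)-3,5-dimethoxyphenyl; the carbinol carbon created in step 5 is carried as an epimer mixture until step 8 removes it.

Step 1
Reactants: 1 syringaldehyde; 2 benzyl bromide
Product: 3 4-(benzyloxy)-3,5-dimethoxybenzaldehyde
Conditions: K2CO3, DMF, 60 °C
Reagents that add atoms: benzyl bromide, BrCc1ccccc1
Why: Williamson ether synthesis, in which the acidic para-formyl phenol is deprotonated by K2CO3 and its phenoxide displaces bromide from the primary benzylic halide, giving a group that withstands the organometallic, NaH, Ru, Zn and Mg reagents ahead and leaves by hydrogenolysis.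

Step 2
Reactants: 3 4-(benzyloxy)-3,5-dimethoxybenzaldehyde; 4 vinylmagnesium bromide
Product: 5 rac-1-Ar-prop-2-en-1-ol
Conditions: THF, −20 → 0 °C; then sat. aq NH4Cl
Reagents that add atoms: vinylmagnesium bromide, C=C[Mg]Br
Why: Grignard 1,2-addition to a non-enolisable aromatic aldehyde, which creates C2 as a racemate that step 3 resolves.

Step 3
Reactants: 5 rac-1-Ar-prop-2-en-1-ol
Product: 6 (S)-1-Ar-prop-2-en-1-ol (the unreacted enantiomer)
Conditions: Novozym 435 (immobilised Candida antarctica lipase B), vinyl acetate, MTBE, 30 °C, stopped just past half conversion; chromatography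
Reagents that add atoms: none
Why: Lipase-catalysed kinetic resolution by irreversible transesterification, in which the empirical size rule for secondary alcohols (aryl large, vinyl medium) predicts acetylation of the R alcohol, so the S alcohol carrying the C2 configuration of the target stays free and is separated from the acetate.

Step 4
Reactants: 6 (S)-1-Ar-prop-2-en-1-ol; 7 2,3-dibromopropene
Product: 8 (1S)-1-Ar-prop-2-en-1-yl 2-bromoprop-2-en-1-yl ether
Conditions: NaH, n-Bu4NI (cat.), THF–DMF, 0 °C → rt
Reagents that add atoms: 2,3-dibromopropene, C=C(Br)CBr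
Why: Williamson ether synthesis in which the sodium alkoxide attacks only the allylic CH2Br of 7 (the vinylic bromide is inert to SN2) and the C–O bond at the stereocentre is not touched, so C2 stays S.

Step 5
Reactants: 8 (1S)-1-Ar-prop-2-en-1-yl 2-bromoprop-2-en-1-yl ether; 3 4-(benzyloxy)-3,5-dimethoxybenzaldehyde
Product: 10 1-Ar-2-({[(1S)-1-Ar-prop-2-en-1-yl]oxy}methyl)prop-2-en-1-ol as a mixture of carbinol epimers, via 2-lithioallyl ether 9 (not isolated)
Conditions: t-BuLi (2.1 equiv), Et2O, −78 °C; then 3, THF, −78 °C; sat. aq NH4Cl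
Reagents that add atoms: none
Why: Bromine–lithium exchange on the vinylic bromide at −78 °C outruns deprotonation and β-alkoxide loss, and the alkenyllithium adds 1,2 to the non-enolisable aldehyde; the new carbinol centre forms without control, which is harmless because step 8 erases it.

Step 6
Reactants: 10 1-Ar-2-({[(1S)-1-Ar-prop-2-en-1-yl]oxy}methyl)prop-2-en-1-ol
Product: 11 [(5S)-5-Ar-2,5-dihydrofuran-3-yl](Ar)methanol (carbinol epimers)
Conditions: second-generation Grubbs catalyst (H2IMes)(PCy3)Cl2Ru=CHPh (4 mol %), CH2Cl2 (0.01 M), 40 °C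
Reagents that add atoms: none
Why: Ring-closing metathesis of a monosubstituted and a 1,1-disubstituted electron-neutral alkene closes the five-membered O1–C5 ring as its C3=C4 olefin with loss of ethene, under neutral conditions that leave C2 untouched.

Step 7
Reactants: 11 [(5S)-5-Ar-2,5-dihydrofuran-3-yl](Ar)methanol; 12 diiodomethane
Product: 13 [(1S,4S,5S)-4-Ar-3-oxabicyclo[3.1.0]hexan-1-yl](Ar)methanol (carbinol epimers; Ar on C4 trans to the cyclopropane CH2)
Conditions: Et2Zn, CH2I2 (4 equiv each), CH2Cl2, −15 → 0 °C; sat. aq NaHCO3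
Reagents that add atoms: diiodomethane, ICI
Why: Hydroxyl-assisted Simmons–Smith cyclopropanation (Et2Zn/CH2I2 variant), in which the zinc alkoxide holds the carbenoid next to C3=C4 and the concerted syn methylene transfer occurs on the ring face opposite the neighbouring C2 aryl group, setting C3 and C4 together without any base that could remove the C2–H; a minor face isomer would be removed after step 8.

Step 8
Reactants: 13 [(1S,4S,5S)-4-Ar-3-oxabicyclo[3.1.0]hexan-1-yl](Ar)methanol
Product: 14 [(1S,4S,5S)-4-Ar-3-oxabicyclo[3.1.0]hexan-1-yl](Ar)methanone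
Conditions: Dess–Martin periodinane, pyridine, CH2Cl2, 0 °C → rt
Reagents that add atoms: none
Why: Dess–Martin oxidation of a secondary benzylic alcohol under pyridine buffering merges both carbinol epimers into one ketone that has no enolisable hydrogen, so none of its three stereocentres can be lost.

Step 9
Reactants: 14 [(1S,4S,5S)-4-Ar-3-oxabicyclo[3.1.0]hexan-1-yl](Ar)methanone
Product: 16 (5R,6S)-2,6-di-Ar-3,7-dioxabicyclo[3.3.0]oct-1-ene (fused cyclic enol ether), via iodomethyl magnesium enolate 15 (not isolated)
Conditions: MgI2 (20 mol %), 2,6-di-tert-butyl-4-methylpyridine (20 mol %), THF, 75 °C, sealed tube; work-up with Et3N-doped Et2O and aq NaHCO3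
Reagents that add atoms: none
Why: Cloke–Wilson rearrangement under iodide/Lewis-acid catalysis: magnesium binds the ketone oxygen, iodide attacks the cyclopropane CH2 from the back in an SN2-type homoconjugate addition that breaks the C4–CH2 bond, and the s-cis ketone rotamer gives the E magnesium enolate 15, whose oxygen lies on the side of the CH2I arm. That oxygen displaces iodide in a 5-exo-tet O-alkylation, which forms the CH2–O bond, closes the dihydrofuran ring onto the oxolane and returns MgI2, whereas 3-exo-tet C-alkylation, or an enolate of the other geometry, can only fall back to 14. The closest known cases are halide- and Lewis-acid-promoted Cloke–Wilson ring expansions of acylcyclopropanes and the MgI2-catalysed opening of singly activated spirocyclopropyl oxindoles at an unsubstituted CH2. No stereocentre is made and none is touched, because the bonds at C2 and C3 stay intact, so the methylene placed anti to the aryl group in step 7 becomes the O–CH2 arm trans to that aryl. The selectivity needed is cleavage of C4–CH2 and not of the ring-fusion bond C4–C3, and it is secured because iodide reaches the primary carbon far more easily than the methine C3 wedged between quaternary C4 and aryl-bearing C2. Since a C=O bond is exchanged for an enol ether, much of the strain energy is spent and the equilibrium may lie only modestly on the product side, hence the moderate temperature, the proton scavenger that protects the enol ether, and the recovery of unchanged 14 (inert in step 10) for recycling.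

Step 10
Reactants: 16 (5R,6S)-2,6-di-Ar-3,7-dioxabicyclo[3.3.0]oct-1-ene
Product: 18 [(3R,4R,5S)-5-Ar-4-(hydroxymethyl)oxolan-3-yl](Ar)methanone, via cyclic hemiketal 17 (not isolated)
Conditions: PPTS (10 mol %), THF–H2O 9:1, 0 °C → rt
Reagents that add atoms: water, O
Why: Acid-catalysed enol ether hydrolysis, in which the proton can reach C4 only on the convex face that already carries H3 (a trans-fused bicyclo[3.3.0] oxocarbenium ion being too strained), which sets C4 as R with the aroyl group cis to the CH2O arm, after which water adds to the aryl-stabilised oxocarbenium ion and hemiketal 17 opens to the conjugated ketone at an acidity where that ketone does not enolise.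

Step 11
Reactants: 18 [(3R,4R,5S)-5-Ar-4-(hydroxymethyl)oxolan-3-yl](Ar)methanone
Product: 19 ciwujiatone
Conditions: H2 (1 atm), 10% Pd/C, EtOAc, rt, stopped at uptake of two equivalents
Reagents that add atoms: none
Why: Catalytic hydrogenolysis of the two phenolic benzyl ethers over Pd/C in a neutral aprotic solvent should be much faster than reduction of the electron-rich aryl ketone or cleavage of the C2–O1 bond, and no acid or base is present that could epimerise C4.

Compound list
1 | syringaldehyde | COc1cc(C=O)cc(OC)c1O | starting material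
2 | benzyl bromide | BrCc1ccccc1 | starting material
3 | 4-(benzyloxy)-3,5-dimethoxybenzaldehyde | COc1cc(C=O)cc(OC)c1OCc1ccccc1 | intermediate
4 | vinylmagnesium bromide | C=C[Mg]Br | starting material
5 | rac-1-[4-(benzyloxy)-3,5-dimethoxyphenyl]prop-2-en-1-ol | C=CC(O)c1cc(OC)c(OCc2ccccc2)c(OC)c1 | intermediate
6 | (S)-1-[4-(benzyloxy)-3,5-dimethoxyphenyl]prop-2-en-1-ol | C=C[C@H](O)c1cc(OC)c(OCc2ccccc2)c(OC)c1 | intermediate
7 | 2,3-dibromopropene | C=C(Br)CBr | starting material
8 | (1S)-1-Ar-prop-2-en-1-yl 2-bromoprop-2-en-1-yl ether | C=C[C@H](OCC(Br)=C)c1cc(OC)c(OCc2ccccc2)c(OC)c1 | intermediate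
9 | (1S)-1-Ar-prop-2-en-1-yl 2-lithioprop-2-en-1-yl ether (not isolated) | C=C[C@H](OCC([Li])=C)c1cc(OC)c(OCc2ccccc2)c(OC)c1 | intermediate
10 | 1-Ar-2-({[(1S)-1-Ar-prop-2-en-1-yl]oxy}methyl)prop-2-en-1-ol, carbinol epimers | C=C[C@H](OCC(=C)C(O)c1cc(OC)c(OCc2ccccc2)c(OC)c1)c1cc(OC)c(OCc2ccccc2)c(OC)c1 | intermediate
11 | [(5S)-5-Ar-2,5-dihydrofuran-3-yl](Ar)methanol, carbinol epimers | OC(c1cc(OC)c(OCc2ccccc2)c(OC)c1)C1=C[C@@H](c2cc(OC)c(OCc3ccccc3)c(OC)c2)OC1 | intermediate
12 | diiodomethane | ICI | starting material
13 | [(1S,4S,5S)-4-Ar-3-oxabicyclo[3.1.0]hexan-1-yl](Ar)methanol, carbinol epimers, Ar trans to cyclopropane CH2 | OC(c1cc(OC)c(OCc2ccccc2)c(OC)c1)[C@]12CO[C@H](c3cc(OC)c(OCc4ccccc4)c(OC)c3)[C@H]1C2 | intermediate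
14 | [(1S,4S,5S)-4-Ar-3-oxabicyclo[3.1.0]hexan-1-yl](Ar)methanone, Ar trans to cyclopropane CH2 | O=C(c1cc(OC)c(OCc2ccccc2)c(OC)c1)[C@]12CO[C@H](c3cc(OC)c(OCc4ccccc4)c(OC)c3)[C@H]1C2 | intermediate
15 | iodomagnesium (E)-enolate of the 2-Ar-3-(iodomethyl)oxolan-4-ylidene aryl ketone, CH2I trans to Ar, enolate O on the C3 side (not isolated) | IC[C@@H]1[C@@H](c2cc(OC)c(OCc3ccccc3)c(OC)c2)OC/C1=C(/O[Mg]I)c1cc(OC)c(OCc2ccccc2)c(OC)c1 | intermediate
16 | (5R,6S)-2,6-bis[4-(benzyloxy)-3,5-dimethoxyphenyl]-3,7-dioxabicyclo[3.3.0]oct-1-ene | COc1cc(C2=C3CO[C@H](c4cc(OC)c(OCc5ccccc5)c(OC)c4)[C@H]3CO2)cc(OC)c1OCc1ccccc1 | intermediate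
17 | cis-fused 2,6-di-Ar-3,7-dioxabicyclo[3.3.0]octan-2-ol, ring-fusion and C6 centres as in 18, hemiketal carbon unassigned (not isolated) | OC1(c2cc(OC)c(OCc3ccccc3)c(OC)c2)OC[C@H]2[C@@H]1CO[C@@H]2c1cc(OC)c(OCc2ccccc2)c(OC)c1 | intermediate
18 | [(3R,4R,5S)-5-Ar-4-(hydroxymethyl)oxolan-3-yl](Ar)methanone | COc1cc(C(=O)[C@H]2CO[C@H](c3cc(OC)c(OCc4ccccc4)c(OC)c3)[C@H]2CO)cc(OC)c1OCc1ccccc1 | intermediate
19 | ciwujiatone, [(3R,4R,5S)-5-(4-hydroxy-3,5-dimethoxyphenyl)-4-(hydroxymethyl)oxolan-3-yl](4-hydroxy-3,5-dimethoxyphenyl)methanone | COc1cc(C(=O)[C@H]2CO[C@H](c3cc(OC)c(O)c(OC)c3)[C@H]2CO)cc(OC)c1O | target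

Total step count: 11. Longest linear sequence: 11 steps (1 to 19; aldehyde 3 is used twice).

Steps most likely to fail

Step 9.
- What may go wrong: the rearrangement may stall at an unfavourable equilibrium, because the released ring strain is nearly cancelled by the loss of the C=O bond. The Lewis acid may also ionise the benzylic C2–O1 bond before the cyclopropane opens.
- Fallback: the rearrangement is split into a stoichiometric opening and an irreversible closure.
- Setting out from 14, Me3SiI (1.05 equiv, CH2Cl2, −78 °C) silylates the ketone oxygen, and iodide opens the cyclopropane at its CH2 to the iodomethyl trimethylsilyl enol ether F1.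
- PPTS in wet THF at 0 °C then protonates C4 on the face away from the adjacent CH2I arm and gives the cis γ-iodo ketone F2.
- AgOTf with 2,6-di-tert-butyl-4-methylpyridine in CH2Cl2 removes iodide as its silver salt while the ketone oxygen closes on the CH2 carbon. Deprotonation of the bicyclic oxocarbenium ion gives 16, where the route is rejoined.

Step 7.
- What may go wrong: facial selectivity may erode for the carbinol epimer whose directing effect opposes the steric bias of the C2 aryl group. Zinc iodide may also ionise the electron-rich benzylic carbinols.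
- Fallback: carbenoid chemistry is replaced by a neutral dipolar cycloaddition on the enone.
- Setting out from 11, Dess–Martin oxidation gives the dihydrofuranyl aryl ketone F3.
- Ethereal CH2N2 at 0 °C adds across C3=C4 anti to the aryl group, with its carbon on the β-carbon C3, to give the cis-fused 1-pyrazoline F4.
- F4 cannot tautomerise at quaternary C4. Irradiation at 350 nm in benzene extrudes nitrogen and closes the cyclopropane to 14, where the route is rejoined.

Step 11.
- What may go wrong: over-reduction, that is hydrogenolysis of the benzylic C2–O1 bond or reduction of the aryl ketone while the second benzyl ether is still being cleaved.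
- Fallback: non-reductive debenzylation. Setting out from 18, BCl3 with pentamethylbenzene as benzyl cation scavenger (CH2Cl2, −78 °C, methanol/NaHCO3 quench) cleaves the central O-benzyl groups, which are activated by chelation with the flanking methoxy oxygens. This leads directly to 19 without any new intermediate.

Further compounds
F1 | step 9 | (E)-trimethylsilyl enol ether of the 2-Ar-3-(iodomethyl)oxolan-4-ylidene aryl ketone, CH2I trans to Ar, OSiMe3 on the C3 side | IC[C@@H]1[C@@H](c2cc(OC)c(OCc3ccccc3)c(OC)c2)OC/C1=C(/O[Si](C)(C)C)c1cc(OC)c(OCc2ccccc2)c(OC)c1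
F2 | step 9 | [(3R,4S,5S)-5-Ar-4-(iodomethyl)oxolan-3-yl](Ar)methanone | COc1cc(C(=O)[C@H]2CO[C@H](c3cc(OC)c(OCc4ccccc4)c(OC)c3)[C@H]2CI)cc(OC)c1OCc1ccccc1
F3 | step 7 | [(5S)-5-Ar-2,5-dihydrofuran-3-yl](Ar)methanone | O=C(c1cc(OC)c(OCc2ccccc2)c(OC)c1)C1=C[C@@H](c2cc(OC)c(OCc3ccccc3)c(OC)c2)OC1
F4 | step 7 | 1-pyrazoline cis-fused to the oxolane at C3–C4, CH2 on C3 and N on C4, both on the face opposite the C2 Ar, aroyl on C4 | O=C(c1cc(OC)c(OCc2ccccc2)c(OC)c1)[C@]12CO[C@H](c3cc(OC)c(OCc4ccccc4)c(OC)c3)[C@H]1CN=N2
F0 | step 11 | none | none
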